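**Strategy.** The decisive disconnection is the bond between quaternary C7 (tricyclo[5.3.1.0(3,8)]undecane numbering) and C1′ of the side chain. C7–C11 is the two-carbon bridge of the bicyclo[2.2.2]octan-10-one and is tied to C3 through ring B (C3–C8), so C7=C11 is the dienophile of an intramolecular Diels–Alder onto a C1=C10(OSi)–C9=C8 diene. C7 can therefore be joined while still planar: the enantiopure side-chain organolithium opens a γ-lactone whose carbonyl carbon is C7 and whose ring oxygen sits on C4, a temporary ring hung on the siloxycyclohexadiene. Methylenation and cycloaddition then create the quaternary centre, whose configuration the tether dictates.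

Key step: step 8

Assumption: in the catalyst-controlled step 1 the catalyst enantiomer named is taken to be the one that delivers the configuration drawn (otherwise its mirror image is used); step 4 calls for the ligand enantiomer that gives the product drawn.

**Step 1**
Reactants: 1 (1E)-3-[(tert-butyldimethylsilyl)oxy]-N,N-dimethylbuta-1,3-dien-1-amine; 2 (E)-2-methylbut-2-enal
Product: 4 (1S,6R)-1,6-dimethyl-4-oxocyclohex-2-ene-1-carbaldehyde, via endo cycloadduct 3 (not isolated)
Conditions: (R,R)-1-naphthyl-TADDOL (20 mol %), toluene, −78 → −40 °C; then AcCl, CH2Cl2, −78 °C → rt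
Reagents that add atoms: none
Why: Diels–Alder reaction of the electron-rich 1-amino-3-siloxydiene with the enal activated by hydrogen bonding to the chiral diol: suprafacial addition turns the (E)-geometry of 2 into the cis relationship of the two methyl groups, the catalyst selects the enal face, and N-acylation/β-elimination with AcCl unveils the enone and removes the amino-bearing stereocentre.

**Step 2**
Reactants: 4 (1S,6R)-1,6-dimethyl-4-oxocyclohex-2-ene-1-carbaldehyde; 5 methyl (2S)-3-bromo-2-methylpropanoate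
Product: 8 (3R,5RS)-5-[(1S,6R)-1,6-dimethyl-4-oxocyclohex-2-en-1-yl]-3-methyloxolan-2-one, via zinc homoenolate 6 (not isolated), via silyloxy ester 7 (not isolated)
Conditions: 5, Zn dust, LiCl, THF, 40 °C; then 4, TMSCl, THF–NMP, 0 °C → rt; then 1 M HCl, THF, rt
Reagents that add atoms: none
Why: Zinc insertion gives the β-zincio ester (zinc homoenolate), whose TMSCl-promoted 1,2-addition to the aldehyde (homoaldol addition; without copper the enone is not attacked) and acid-induced lactonisation give the γ-lactone; the methyl-bearing stereocentre comes unchanged from 5, and the new carbinol centre next to the quaternary carbon is expected to form with little selectivity, so both epimers are carried until steps 10 and 12 make it uniform.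

**Step 3**
Reactants: 8 (3R,5RS)-5-[(1S,6R)-1,6-dimethyl-4-oxocyclohex-2-en-1-yl]-3-methyloxolan-2-one
Product: 9 (3R,5RS)-5-[(1R,6R)-4-[(tert-butyldimethylsilyl)oxy]-1,6-dimethylcyclohexa-2,4-dien-1-yl]-3-methyloxolan-2-one
Conditions: TBSOTf, Et3N, CH2Cl2, −78 → 0 °C
Reagents that add atoms: tert-butyldimethylsilyl trifluoromethanesulfonate, CC(C)(C)[Si](C)(C)OS(=O)(=O)C(F)(F)F
Why: Soft enolisation/O-silylation of the enone: because the γ-carbon is quaternary only the α′-CH2 can be deprotonated, so the cross-conjugated 2-siloxy-1,3-diene forms, which masks the ketone towards the organolithium of step 8 and is the diene of step 11, while the lactone is not enolised by Et3N.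

**Step 4**
Reactants: 10 3-methylbut-3-en-1-ol
Product: 11 2-[(2S)-2-methyloxiran-2-yl]ethan-1-ol
Conditions: Hf(Ot-Bu)4 (cat.), C2-symmetric bis-hydroxamic acid ligand (cat.), cumene hydroperoxide, DMPU, 4 Å MS, toluene, 0 °C
Reagents that add atoms: cumene hydroperoxide, CC(C)(OO)c1ccccc1
Why: Hydroxyl-directed catalytic asymmetric epoxidation of a homoallylic alcohol with a Hf(IV)–bis-hydroxamic acid complex and a hydroperoxide, in which the chiral ligand selects the alkene face and so sets the carbinol stereocentre that becomes C3′ of the side chain.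

**Step 5**
Reactants: 11 2-[(2S)-2-methyloxiran-2-yl]ethan-1-ol
Product: 12 (3S)-3-methylpent-4-ene-1,3-diol
Conditions: Me3S+ I−, n-BuLi, THF, −10 °C → rt
Reagents that add atoms: trimethylsulfonium iodide, C[S+](C)C.[I-]
Why: One-carbon homologation of an epoxide to an allylic alcohol with dimethylsulfonium methylide: the ylide opens the epoxide at its CH2, deprotonation gives the β-oxido sulfonium ylide, and elimination of dimethyl sulfide forms the vinyl group while the quaternary C–O stereocentre is untouched.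

**Step 6**
Reactants: 12 (3S)-3-methylpent-4-ene-1,3-diol
Product: 13 (3S)-5-iodo-3-methylpent-1-en-3-ol
Conditions: I2, PPh3, imidazole, CH2Cl2, 0 °C
Reagents that add atoms: iodine, II
Why: Appel-type iodination (PPh3/I2/imidazole), an SN2 displacement of the oxyphosphonium that is selective for the primary alcohol over the hindered tertiary allylic one.

**Step 7**
Reactants: 13 (3S)-5-iodo-3-methylpent-1-en-3-ol
Product: 14 triethyl{[(3S)-5-iodo-3-methylpent-1-en-3-yl]oxy}silane
Conditions: TESOTf, 2,6-lutidine, CH2Cl2, −78 → 0 °C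
Reagents that add atoms: triethylsilyl trifluoromethanesulfonate, CC[Si](CC)(CC)OS(=O)(=O)C(F)(F)F
Why: Silylation of the hindered tertiary alcohol with a silyl triflate and a non-nucleophilic base gives a TES ether that survives steps 8–13 and is removed together with the silyl enol ether in step 14.

**Step 8**
Reactants: 9 (3R,5RS)-5-[(1R,6R)-4-[(tert-butyldimethylsilyl)oxy]-1,6-dimethylcyclohexa-2,4-dien-1-yl]-3-methyloxolan-2-one; 14 triethyl{[(3S)-5-iodo-3-methylpent-1-en-3-yl]oxy}silane
Product: 16 (1RS,3R,7S)-1-[(1R,6R)-4-[(tert-butyldimethylsilyl)oxy]-1,6-dimethylcyclohexa-2,4-dien-1-yl]-1-hydroxy-3,7-dimethyl-7-[(triethylsilyl)oxy]non-8-en-4-one, via side-chain alkyllithium 15 (not isolated)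
Conditions: 14, t-BuLi (2.1 equiv), Et2O–pentane, −78 °C; then 9, Et2O, −78 °C; then H2O
Reagents that add atoms: none
Why: Iodine–lithium exchange gives the primary alkyllithium 15, which adds to the lactone carbonyl (C7 of the target) to form a lithium lactolate that is stable at −78 °C and opens to the γ-hydroxy ketone on work-up (acyl substitution of a lactone by an organolithium, a known route to hydroxy ketones). No ring is closed; the temporary oxolanone ring is opened and its oxygen is left on C4. No stereocentre is formed: C3′ of 15 and the methyl-bearing α-carbon of the lactone (C6) are carried through, the latter because carbonyl addition of an unhindered primary alkyllithium at −78 °C in ether should outrun α-deprotonation. The selectivity needed is mono-addition and chemoselectivity for the lactone; the persistent tetrahedral lactolate secures the first, and the only other carbonyl is masked as the TBS dienol ether. Keeping C7 trigonal at this stage defers the quaternary stereocentre to the tether-controlled cycloaddition of step 11.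

**Step 9**
Reactants: 16 (1RS,3R,7S)-1-[(1R,6R)-4-[(tert-butyldimethylsilyl)oxy]-1,6-dimethylcyclohexa-2,4-dien-1-yl]-1-hydroxy-3,7-dimethyl-7-[(triethylsilyl)oxy]non-8-en-4-one
Product: 17 (1RS,3R,7S)-1-[(1R,6R)-4-[(tert-butyldimethylsilyl)oxy]-1,6-dimethylcyclohexa-2,4-dien-1-yl]-3,7-dimethyl-4-methylidene-7-[(triethylsilyl)oxy]non-8-en-1-ol
Conditions: Tebbe reagent (excess), pyridine, THF–toluene, −40 → 0 °C
Reagents that add atoms: Tebbe reagent, C[Al-]1(C)C[Ti](C2C=CC=C2)(C2C=CC=C2)[Cl+]1
Why: Tebbe methylenation (titanium methylidene, [2+2]/retro-[2+2] through an oxatitanacyclobutane) is non-basic, so the ketone becomes the 1,1-disubstituted alkene C7=C11 without epimerising the adjacent methyl-bearing stereocentre, and the free hydroxyl only consumes excess reagent.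

**Step 10**
Reactants: 17 (1RS,3R,7S)-1-[(1R,6R)-4-[(tert-butyldimethylsilyl)oxy]-1,6-dimethylcyclohexa-2,4-dien-1-yl]-3,7-dimethyl-4-methylidene-7-[(triethylsilyl)oxy]non-8-en-1-ol
Product: 18 (3R,7S)-1-[(1R,6R)-4-[(tert-butyldimethylsilyl)oxy]-1,6-dimethylcyclohexa-2,4-dien-1-yl]-3,7-dimethyl-4-methylidene-7-[(triethylsilyl)oxy]non-8-en-1-one
Conditions: Dess–Martin periodinane, pyridine, CH2Cl2, 0 °C → rt
Reagents that add atoms: none
Why: Dess–Martin oxidation of the secondary alcohol converges both carbinol epimers to a single ketone under buffered, non-acidic conditions that the silyl dienol ether and the silyl ether tolerate.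

**Step 11**
Reactants: 18 (3R,7S)-1-[(1R,6R)-4-[(tert-butyldimethylsilyl)oxy]-1,6-dimethylcyclohexa-2,4-dien-1-yl]-3,7-dimethyl-4-methylidene-7-[(triethylsilyl)oxy]non-8-en-1-one
Product: 19 (1R,2R,3S,6R,7S,8S)-10-[(tert-butyldimethylsilyl)oxy]-2,3,6-trimethyl-7-[(3S)-3-methyl-3-[(triethylsilyl)oxy]pent-4-en-1-yl]tricyclo[5.3.1.0(3,8)]undec-9-en-4-one
Conditions: toluene (0.01 M), BHT (cat.), 200 °C, sealed tube
Reagents that add atoms: none
Why: Thermal type-1 intramolecular Diels–Alder reaction of the 2-siloxycyclohexa-1,3-diene with the tethered unactivated 1,1-disubstituted alkene: the three-atom tether (C4–C5–C6) from C3 allows only C8–C7 and C1–C11 bonding on the diene face that carries the tether, which closes ring B and the bicyclo[2.2.2]octene and sets C1, C7 and C8 relative to C3, with the C2 methyl on the far face and the side chain forced syn to the enol-ether bridge.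

**Step 12**
Reactants: 19 (1R,2R,3S,6R,7S,8S)-10-[(tert-butyldimethylsilyl)oxy]-2,3,6-trimethyl-7-[(3S)-3-methyl-3-[(triethylsilyl)oxy]pent-4-en-1-yl]tricyclo[5.3.1.0(3,8)]undec-9-en-4-one
Product: 20 (1R,2R,3S,4R,6R,7S,8S)-10-[(tert-butyldimethylsilyl)oxy]-2,3,6-trimethyl-7-[(3S)-3-methyl-3-[(triethylsilyl)oxy]pent-4-en-1-yl]tricyclo[5.3.1.0(3,8)]undec-9-en-4-ol
Conditions: SmI2, i-PrOH, THF–HMPA, rt
Reagents that add atoms: none
Why: Single-electron (ketyl) reduction with SmI2 and a proton source should give the equatorial C4 alcohol, the thermodynamic epimer, because an axial C4–OH on chair ring B would be 1,3-diaxial to the axial C6 methyl group (the same methyl blocks axial hydride delivery, which is why a hydride reagent is not used); the silyl enol ether, both alkenes and the allylic silyl ether are not reduced.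

**Step 13**
Reactants: 20 (1R,2R,3S,4R,6R,7S,8S)-10-[(tert-butyldimethylsilyl)oxy]-2,3,6-trimethyl-7-[(3S)-3-methyl-3-[(triethylsilyl)oxy]pent-4-en-1-yl]tricyclo[5.3.1.0(3,8)]undec-9-en-4-ol
Product: 21 (1R,2R,3S,4R,6R,7S,8S)-10-[(tert-butyldimethylsilyl)oxy]-2,3,6-trimethyl-7-[(3S)-3-methyl-3-[(triethylsilyl)oxy]pent-4-en-1-yl]tricyclo[5.3.1.0(3,8)]undec-9-en-4-yl acetate
Conditions: Ac2O, DMAP, pyridine, CH2Cl2, rt
Reagents that add atoms: acetic anhydride, CC(=O)OC(C)=O
Why: DMAP-catalysed acylation (nucleophilic catalysis through the N-acetylpyridinium ion) esterifies the hindered equatorial secondary alcohol with retention, and no other hydroxyl is free.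

**Step 14**
Reactants: 21 (1R,2R,3S,4R,6R,7S,8S)-10-[(tert-butyldimethylsilyl)oxy]-2,3,6-trimethyl-7-[(3S)-3-methyl-3-[(triethylsilyl)oxy]pent-4-en-1-yl]tricyclo[5.3.1.0(3,8)]undec-9-en-4-yl acetate
Product: 22 (1R,2R,3S,4R,6R,7S,8S)-7-[(3S)-3-hydroxy-3-methylpent-4-en-1-yl]-2,3,6-trimethyl-10-oxotricyclo[5.3.1.0(3,8)]undecan-4-yl acetate (CNP0281208.1)
Conditions: HF·pyridine, pyridine, THF, 0 °C → rt
Reagents that add atoms: none
Why: Fluoride-mediated desilylation cleaves both Si–O bonds: the silyl enol ether is protonated at C9 to release the C10 ketone (no stereocentre is created and the bridgeheads cannot enolise) and the tertiary TES ether gives the free allylic alcohol, while the acetate is stable to buffered HF.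

**Compound list**
1 | (1E)-3-[(tert-butyldimethylsilyl)oxy]-N,N-dimethylbuta-1,3-dien-1-amine | CN(C)/C=C/C(=C)O[Si](C)(C)C(C)(C)C | starting material
2 | (E)-2-methylbut-2-enal | C/C=C(\C)C=O | starting material
3 | (1S,2R,6R)-4-[(tert-butyldimethylsilyl)oxy]-2-(dimethylamino)-1,6-dimethylcyclohex-3-ene-1-carbaldehyde (endo cycloadduct) | O=C[C@]1(C)[C@H](N(C)C)C=C(O[Si](C)(C)C(C)(C)C)C[C@H]1C | intermediate (not isolated)
4 | (1S,6R)-1,6-dimethyl-4-oxocyclohex-2-ene-1-carbaldehyde | O=C[C@]1(C)C=CC(=O)C[C@H]1C | intermediate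
5 | methyl (2S)-3-bromo-2-methylpropanoate | COC(=O)[C@H](C)CBr | starting material
6 | bromo[(2S)-3-methoxy-2-methyl-3-oxopropyl]zinc | COC(=O)[C@H](C)C[Zn]Br | intermediate (not isolated)
7 | methyl (2R,4RS)-4-[(1S,6R)-1,6-dimethyl-4-oxocyclohex-2-en-1-yl]-2-methyl-4-[(trimethylsilyl)oxy]butanoate (both C4 epimers) | COC(=O)[C@H](C)CC(O[Si](C)(C)C)[C@]1(C)C=CC(=O)C[C@H]1C | intermediate (not isolated)
8 | (3R,5RS)-5-[(1S,6R)-1,6-dimethyl-4-oxocyclohex-2-en-1-yl]-3-methyloxolan-2-one (both C5 epimers) | C[C@@H]1CC(OC1=O)[C@]2(C)C=CC(=O)C[C@H]2C | intermediate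
9 | (3R,5RS)-5-[(1R,6R)-4-[(tert-butyldimethylsilyl)oxy]-1,6-dimethylcyclohexa-2,4-dien-1-yl]-3-methyloxolan-2-one (both C5 epimers) | C[C@@H]1CC(OC1=O)[C@]2(C)C=CC(O[Si](C)(C)C(C)(C)C)=C[C@H]2C | intermediate
10 | 3-methylbut-3-en-1-ol | C=C(C)CCO | starting material
11 | 2-[(2S)-2-methyloxiran-2-yl]ethan-1-ol | C1[C@@](C)(O1)CCO | intermediate
12 | (3S)-3-methylpent-4-ene-1,3-diol | C=C[C@@](C)(O)CCO | intermediate
13 | (3S)-5-iodo-3-methylpent-1-en-3-ol | C=C[C@@](C)(O)CCI | intermediate
14 | triethyl{[(3S)-5-iodo-3-methylpent-1-en-3-yl]oxy}silane | C=C[C@@](C)(O[Si](CC)(CC)CC)CCI | intermediate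
15 | {(3S)-3-methyl-3-[(triethylsilyl)oxy]pent-4-en-1-yl}lithium | C=C[C@@](C)(O[Si](CC)(CC)CC)CC[Li] | intermediate (not isolated)
16 | (1RS,3R,7S)-1-[(1R,6R)-4-[(tert-butyldimethylsilyl)oxy]-1,6-dimethylcyclohexa-2,4-dien-1-yl]-1-hydroxy-3,7-dimethyl-7-[(triethylsilyl)oxy]non-8-en-4-one (both C1 epimers) | C=C[C@@](C)(O[Si](CC)(CC)CC)CCC(=O)[C@H](C)CC(O)[C@]1(C)C=CC(O[Si](C)(C)C(C)(C)C)=C[C@H]1C | intermediate
17 | (1RS,3R,7S)-1-[(1R,6R)-4-[(tert-butyldimethylsilyl)oxy]-1,6-dimethylcyclohexa-2,4-dien-1-yl]-3,7-dimethyl-4-methylidene-7-[(triethylsilyl)oxy]non-8-en-1-ol (both C1 epimers) | C=C[C@@](C)(O[Si](CC)(CC)CC)CCC(=C)[C@H](C)CC(O)[C@]1(C)C=CC(O[Si](C)(C)C(C)(C)C)=C[C@H]1C | intermediate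
18 | (3R,7S)-1-[(1R,6R)-4-[(tert-butyldimethylsilyl)oxy]-1,6-dimethylcyclohexa-2,4-dien-1-yl]-3,7-dimethyl-4-methylidene-7-[(triethylsilyl)oxy]non-8-en-1-one | C=C[C@@](C)(O[Si](CC)(CC)CC)CCC(=C)[C@H](C)CC(=O)[C@]1(C)C=CC(O[Si](C)(C)C(C)(C)C)=C[C@H]1C | intermediate
19 | (1R,2R,3S,6R,7S,8S)-10-[(tert-butyldimethylsilyl)oxy]-2,3,6-trimethyl-7-[(3S)-3-methyl-3-[(triethylsilyl)oxy]pent-4-en-1-yl]tricyclo[5.3.1.0(3,8)]undec-9-en-4-one | C=C[C@@](C)(O[Si](CC)(CC)CC)CC[C@@]12C[C@H]3C(O[Si](C)(C)C(C)(C)C)=C[C@@H]1[C@](C)([C@@H]3C)C(=O)C[C@H]2C | intermediate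
20 | (1R,2R,3S,4R,6R,7S,8S)-10-[(tert-butyldimethylsilyl)oxy]-2,3,6-trimethyl-7-[(3S)-3-methyl-3-[(triethylsilyl)oxy]pent-4-en-1-yl]tricyclo[5.3.1.0(3,8)]undec-9-en-4-ol | C=C[C@@](C)(O[Si](CC)(CC)CC)CC[C@@]12C[C@H]3C(O[Si](C)(C)C(C)(C)C)=C[C@@H]1[C@](C)([C@@H]3C)[C@H](O)C[C@H]2C | intermediate
21 | (1R,2R,3S,4R,6R,7S,8S)-10-[(tert-butyldimethylsilyl)oxy]-2,3,6-trimethyl-7-[(3S)-3-methyl-3-[(triethylsilyl)oxy]pent-4-en-1-yl]tricyclo[5.3.1.0(3,8)]undec-9-en-4-yl acetate | C=C[C@@](C)(O[Si](CC)(CC)CC)CC[C@@]12C[C@H]3C(O[Si](C)(C)C(C)(C)C)=C[C@@H]1[C@](C)([C@@H]3C)[C@H](OC(C)=O)C[C@H]2C | intermediate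
22 | (1R,2R,3S,4R,6R,7S,8S)-7-[(3S)-3-hydroxy-3-methylpent-4-en-1-yl]-2,3,6-trimethyl-10-oxotricyclo[5.3.1.0(3,8)]undecan-4-yl acetate | C=C[C@@](C)(O)CC[C@@]12C[C@H]3C(=O)C[C@@H]1[C@](C)([C@@H]3C)[C@H](OC(C)=O)C[C@H]2C | target

**Step count.** Total: 14 steps. Longest linear sequence: 11 steps (steps 4–14, from 3-methylbut-3-en-1-ol 10); the core branch from 1 and 2 is 10 steps.

**Steps most likely to fail, with fallbacks**

1. Step 11 (thermal cycloaddition). The unactivated 1,1-disubstituted alkene may add too slowly, so that 1,5-hydrogen shift in the diene or loss of the silyl enol ether competes at 200 °C. The fallback activates the dienophile and sets out from 16. Peterson olefination with lithiated (phenylsulfonyl)(trimethylsilyl)methane (THF, −78 °C → rt) should give the vinyl sulfone F1 (alkene isomers, inconsequential). Dess–Martin oxidation gives the ketone F2. The electron-poor alkene should then add to the siloxydiene well below 200 °C (toluene, 110–140 °C), with the tether again fixing regio- and facial selectivity, to give the cycloadduct sulfone F3 (epimers at C11). Reductive desulfonylation (Na/Hg, Na2HPO4, MeOH–THF, −20 °C) returns to the route at 19.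

2. Step 12 (reduction at C4). Protonation under kinetic control may give poor facial selectivity and leave the axial alcohol. The fallback sets the carbinol before the cycloaddition by reagent control and sets out from 18. Corey–Bakshi–Shibata reduction ((S)-Me-CBS, catecholborane, toluene, −78 °C), with the quaternary ring carbon as the large group, should give the single (1R)-alcohol F4. Acetylation (Ac2O, DMAP) gives the acetate F5. Cycloaddition under the conditions of step 11 then returns to the route at 21.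

3. Step 8 (key addition). α-Deprotonation of the lactone (with erosion of the methyl stereocentre), 1,4-silyl migration in 15, or collapse of the lactolate with double addition may compete. The fallback changes the acyl electrophile and sets out from 9. Aminolysis with MeNH(OMe)·HCl/i-PrMgCl (THF, −20 °C) should give the γ-hydroxy Weinreb amide F6. After deprotonation of its hydroxyl with i-PrMgCl, addition of 15 gives a chelated tetrahedral intermediate that cannot over-add and releases 16 on work-up, where the fallback rejoins the route.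

**Further compounds**
F1 | step 11 | (1RS,3R,7S)-1-[(1R,6R)-4-[(tert-butyldimethylsilyl)oxy]-1,6-dimethylcyclohexa-2,4-dien-1-yl]-3,7-dimethyl-4-[(phenylsulfonyl)methylidene]-7-[(triethylsilyl)oxy]non-8-en-1-ol | C=C[C@@](C)(O[Si](CC)(CC)CC)CCC(=CS(=O)(=O)c1ccccc1)[C@H](C)CC(O)[C@]2(C)C=CC(O[Si](C)(C)C(C)(C)C)=C[C@H]2C
F2 | step 11 | (3R,7S)-1-[(1R,6R)-4-[(tert-butyldimethylsilyl)oxy]-1,6-dimethylcyclohexa-2,4-dien-1-yl]-3,7-dimethyl-4-[(phenylsulfonyl)methylidene]-7-[(triethylsilyl)oxy]non-8-en-1-one | C=C[C@@](C)(O[Si](CC)(CC)CC)CCC(=CS(=O)(=O)c1ccccc1)[C@H](C)CC(=O)[C@]2(C)C=CC(O[Si](C)(C)C(C)(C)C)=C[C@H]2C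
F3 | step 11 | (1R,2R,3S,6R,7S,8R,11RS)-10-[(tert-butyldimethylsilyl)oxy]-2,3,6-trimethyl-7-[(3S)-3-methyl-3-[(triethylsilyl)oxy]pent-4-en-1-yl]-11-(phenylsulfonyl)tricyclo[5.3.1.0(3,8)]undec-9-en-4-one | C=C[C@@](C)(O[Si](CC)(CC)CC)CC[C@@]12C(S(=O)(=O)c4ccccc4)[C@H]3C(O[Si](C)(C)C(C)(C)C)=C[C@@H]1[C@](C)([C@@H]3C)C(=O)C[C@H]2C
F4 | step 12 | (1R,3R,7S)-1-[(1R,6R)-4-[(tert-butyldimethylsilyl)oxy]-1,6-dimethylcyclohexa-2,4-dien-1-yl]-3,7-dimethyl-4-methylidene-7-[(triethylsilyl)oxy]non-8-en-1-ol | C=C[C@@](C)(O[Si](CC)(CC)CC)CCC(=C)[C@H](C)C[C@@H](O)[C@]1(C)C=CC(O[Si](C)(C)C(C)(C)C)=C[C@H]1C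
F5 | step 12 | (1R,3R,7S)-1-[(1R,6R)-4-[(tert-butyldimethylsilyl)oxy]-1,6-dimethylcyclohexa-2,4-dien-1-yl]-3,7-dimethyl-4-methylidene-7-[(triethylsilyl)oxy]non-8-en-1-yl acetate | C=C[C@@](C)(O[Si](CC)(CC)CC)CCC(=C)[C@H](C)C[C@@H](OC(C)=O)[C@]1(C)C=CC(O[Si](C)(C)C(C)(C)C)=C[C@H]1C
F6 | step 8 | (2R,4RS)-4-[(1R,6R)-4-[(tert-butyldimethylsilyl)oxy]-1,6-dimethylcyclohexa-2,4-dien-1-yl]-4-hydroxy-N-methoxy-N,2-dimethylbutanamide | CON(C)C(=O)[C@H](C)CC(O)[C@]1(C)C=CC(O[Si](C)(C)C(C)(C)C)=C[C@H]1C
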